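**Plan**

- Numbering (decahydronaphthalene): C2 carries Me and the aryl ether oxygen, C4a the angular Me, C7 the 2-hydroxypropan-2-yl group, C8a the ring-fusion H; ring A = C1–C4/C4a/C8a, ring B = C4a/C5–C8/C8a.
- Cuts, in retrosynthetic order: side-chain O–Si; biaryl C–C (Suzuki–Miyaura) and aryl–allyl C–C (Stille); C2–O–aryl (O-arylation of the tertiary alcohol with a diaryliodonium salt); C2–CH3 (methyl addition to the C2 ketone); then the strategic cut C4a–C5.
- Enabling feature: in ring A the oxygen-bearing C2 stands para to the methyl-bearing quaternary C4a, so ring A is a hidden p-cresol whose para carbon (C4a) is nucleophilic as the phenoxide. Its ring neighbour C8a carries the chain C8–C7–C6–C5, and a primary bromide at C5 closes ring B onto C4a by alkylative dearomatization.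
- Forward: aromatic ring A first; the chain is attached at benzylic C8 (Wittig, hydrogenation, lactone opening, Grignard); ring B is closed in the key step, which also creates the quaternary centre and leaves the cross-conjugated dienone; ring A is then reduced to the trans-decalone, methylated and O-arylated, and the honokiol unit is completed by two cross-couplings.
- Stereochemistry: C7 by catalytic asymmetric hydrogenation; C4a relayed from C7 in the key step; C8a from C4a (dissolving-metal reduction, trans fusion); C2 from the locked chair (equatorial methyl delivery, axial oxygen).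

Key step: step 6

Assumption: one enantiomer of the ligand in step 2 is taken to deliver the (S)-lactone; the sense of induction is to be established on the first run.

**Route**

Step 1
Reactants: 1 5-methoxy-2-methylbenzaldehyde; 2 3-(triphenylphosphoranylidene)oxolan-2-one
Product: 3 (E)-3-[(5-methoxy-2-methylphenyl)methylidene]oxolan-2-one
Conditions: toluene, 110 °C
Reagents that add atoms: none
Why: Wittig olefination with a stabilized ylide should give the (E)-arylidene lactone (aryl cis to the ring CH2); no stereocentre is formed.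

Step 2
Reactants: 3 (E)-3-[(5-methoxy-2-methylphenyl)methylidene]oxolan-2-one
Product: 4 (S)-3-[(5-methoxy-2-methylphenyl)methyl]oxolan-2-one
Conditions: H2 (30 bar), [Ir(cod)(tBu-PHOX)]BArF (1 mol %, catalyst enantiomer chosen to give 4), CH2Cl2, rt
Reagents that add atoms: none
Why: Asymmetric hydrogenation of an exocyclic α-arylidene lactone with an iridium phosphine–oxazoline catalyst should set the lactone α-carbon (future C7) as (S) by catalyst-controlled face selection.

Step 3
Reactants: 4 (S)-3-[(5-methoxy-2-methylphenyl)methyl]oxolan-2-one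
Product: 6 methyl (2S)-4-bromo-2-[(5-hydroxy-2-methylphenyl)methyl]butanoate, via boron-bound bromo carboxylate 5 (not isolated)
Conditions: BBr3 (3 equiv), CH2Cl2, −78 °C → rt; then MeOH, 0 °C → rt
Reagents that add atoms: boron tribromide BrB(Br)Br; methanol CO
Why: Lewis-acid cleavage of the aryl methyl ether and bromide opening of the activated lactone at its O–CH2 carbon (SN2), followed by methanolysis of the acyloxyborane, should give the phenolic γ-bromo ester without touching the stereocentre.

Step 4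
Reactants: 6 methyl (2S)-4-bromo-2-[(5-hydroxy-2-methylphenyl)methyl]butanoate
Product: 7 3-[(2S)-4-bromo-2-(2-hydroxypropan-2-yl)butyl]-4-methylphenol
Conditions: MeMgBr (4 equiv), THF, −20 → 0 °C; aq NH4Cl
Reagents that add atoms: methylmagnesium bromide C[Mg]Br
Why: Double Grignard addition to the ester should give the dimethyl carbinol; the magnesium alkoxide is too weak a nucleophile to displace the primary bromide at or below 0 °C, as in the analogous preparation of 5-bromo-2-methylpentan-2-ol.

Step 5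
Reactants: 7 3-[(2S)-4-bromo-2-(2-hydroxypropan-2-yl)butyl]-4-methylphenol
Product: 8 triethyl({2-[(2S)-4-bromo-1-{2-methyl-5-[(triethylsilyl)oxy]phenyl}butan-2-yl]propan-2-yl}oxy)silane
Conditions: TESOTf (2.5 equiv), 2,6-lutidine, CH2Cl2, −78 → 0 °C
Reagents that add atoms: triethylsilyl trifluoromethanesulfonate CC[Si](CC)(CC)OS(=O)(=O)C(F)(F)F
Why: Silyl triflate silylation of both hydroxyls masks the tertiary alcohol (no tetrahydrofuran closure, later distinction from the C2 alcohol), makes the C7 substituent bulky and turns the phenol into a fluoride-triggered phenoxide precursor.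

Step 6
Reactants: 8 triethyl({2-[(2S)-4-bromo-1-{2-methyl-5-[(triethylsilyl)oxy]phenyl}butan-2-yl]propan-2-yl}oxy)silane
Product: 10 (4aS,7R)-4a-methyl-7-{2-[(triethylsilyl)oxy]propan-2-yl}-5,6,7,8-tetrahydronaphthalen-2(4aH)-one, via tetrabutylammonium phenoxide 9 (not isolated)
Conditions: TBAF (1.0 equiv), THF, 0 °C → 60 °C, 0.01 M
Reagents that add atoms: none
Why: Fluoride cleaves the aryl O–Si bond selectively, and the free phenoxide 9 attacks the primary C–Br carbon through its para carbon (the ring carbon that bears the methyl group) in an SN2 alkylative dearomatization that expels bromide and leaves the cross-conjugated dienone. The closest known reaction type is the intramolecular para-C-alkylation of phenoxides by tethered alkyl halides or sulfonates, which gives 4,4-disubstituted cyclohexadienones. Ring B closes in the 6-exo-tet mode, the chain terminus C5 bonding to C4a, the aromatic neighbour of the chain-bearing carbon C8a. The new quaternary centre C4a is controlled by the chain stereocentre C7: in the chair-like transition state the bulky 2-(triethylsilyloxy)propan-2-yl group stays equatorial, which places it cis to the angular methyl, itself axial on ring B. The step needs C- over O-alkylation and para over ortho attack: the meta tether cannot reach oxygen without a meta-bridged ring and high dilution suppresses intermolecular O-alkylation, while the para carbon carries the largest phenoxide coefficient and leads to the stable cross-conjugated dienone, whereas attack at the free ortho carbon would pass through the less stable linearly conjugated dienone. The tertiary silyl ether should survive because only one equivalent of fluoride is present, so no alkoxide forms that could close a tetrahydrofuran onto the bromide.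

Step 7
Reactants: 10 (4aS,7R)-4a-methyl-7-{2-[(triethylsilyl)oxy]propan-2-yl}-5,6,7,8-tetrahydronaphthalen-2(4aH)-one
Product: 11 (4aS,7R)-4a-methyl-7-{2-[(triethylsilyl)oxy]propan-2-yl}-4,4a,5,6,7,8-hexahydronaphthalen-2(3H)-one
Conditions: H2 (1 atm), RhCl(PPh3)3 (5 mol %), benzene/EtOH 1:1, rt
Reagents that add atoms: none
Why: Homogeneous hydrogenation with the rhodium chloride tris(triphenylphosphine) complex should saturate only the disubstituted C3=C4 bond of the cross-conjugated dienone and leave the trisubstituted enone; no stereocentre is formed.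

Step 8
Reactants: 11 (4aS,7R)-4a-methyl-7-{2-[(triethylsilyl)oxy]propan-2-yl}-4,4a,5,6,7,8-hexahydronaphthalen-2(3H)-one
Product: 12 (4aS,7R,8aS)-4a-methyl-7-{2-[(triethylsilyl)oxy]propan-2-yl}octahydronaphthalen-2(1H)-one
Conditions: Li (2.5 equiv), NH3(l)/THF, t-BuOH (1 equiv), −78 °C; then solid NH4Cl
Reagents that add atoms: none
Why: Dissolving-metal (Birch-type) reduction of the enone should protonate the β-carbon C8a axially, anti to the angular methyl, and so give the trans ring fusion under control of C4a.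

Step 9
Reactants: 12 (4aS,7R,8aS)-4a-methyl-7-{2-[(triethylsilyl)oxy]propan-2-yl}octahydronaphthalen-2(1H)-one
Product: 13 (2R,4aS,7R,8aS)-2,4a-dimethyl-7-{2-[(triethylsilyl)oxy]propan-2-yl}decahydronaphthalen-2-ol
Conditions: MeTi(OiPr)3 (2 equiv, from MeLi and ClTi(OiPr)3), Et2O, −30 °C → rt
Reagents that add atoms: methyltitanium triisopropoxide C[Ti](OC(C)C)(OC(C)C)OC(C)C
Why: Carbonyl addition of a bulky methyltitanium reagent to the conformationally locked cyclohexanone should occur from the equatorial direction, which gives the axial tertiary alcohol with equatorial methyl (2R).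

Step 10
Reactants: 14 4-bromo-2-chloro-1-iodobenzene
Product: 16 (4-bromo-2-chlorophenyl)(2,4,6-trimethoxyphenyl)iodonium 4-methylbenzenesulfonate, via hydroxy(tosyloxy)iodoarene 15 (not isolated)
Conditions: mCPBA, TsOH·H2O, MeCN, 77 °C; then 1,3,5-trimethoxybenzene, rt
Reagents that add atoms: 1,3,5-trimethoxybenzene COc1cc(OC)cc(OC)c1; 4-methylbenzenesulfonic acid Cc1ccc(S(=O)(=O)O)cc1
Why: One-pot oxidation of the aryl iodide to the trivalent iodine tosylate and electrophilic substitution of trimethoxybenzene should give the unsymmetrical diaryliodonium salt; no stereocentre is involved.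

Step 11
Reactants: 13 (2R,4aS,7R,8aS)-2,4a-dimethyl-7-{2-[(triethylsilyl)oxy]propan-2-yl}decahydronaphthalen-2-ol; 16 (4-bromo-2-chlorophenyl)(2,4,6-trimethoxyphenyl)iodonium 4-methylbenzenesulfonate
Product: 18 (2R,4aS,7R,8aS)-2-(4-bromo-2-chlorophenoxy)-2,4a-dimethyl-7-{2-[(triethylsilyl)oxy]propan-2-yl}decahydronaphthalene, via sodium alkoxide 17 (not isolated)
Conditions: NaH, toluene/THF, rt; then 16, rt → 40 °C
Reagents that add atoms: none
Why: Metal-free O-arylation of a tertiary alkoxide by ligand coupling on trivalent iodine should transfer the electron-poor, ortho-substituted aryl group (trimethoxyphenyl is the non-transferred ligand) and, since the bond forms at oxygen, keep the C2 configuration.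

Step 12
Reactants: 18 (2R,4aS,7R,8aS)-2-(4-bromo-2-chlorophenoxy)-2,4a-dimethyl-7-{2-[(triethylsilyl)oxy]propan-2-yl}decahydronaphthalene
Product: 19 (2R,4aS,7R,8aS)-2-(4-allyl-2-chlorophenoxy)-2,4a-dimethyl-7-{2-[(triethylsilyl)oxy]propan-2-yl}decahydronaphthalene
Conditions: allylSnBu3, Pd(PPh3)4 (5 mol %), toluene, 100 °C
Reagents that add atoms: allyltributylstannane C=CC[Sn](CCCC)(CCCC)CCCC
Why: Stille coupling should take place only at C–Br, because oxidative addition of zerovalent palladium with triphenylphosphine into the hindered C–Cl bond is much slower.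

Step 13
Reactants: 20 2-allyl-4-bromophenol
Product: 21 2-allyl-4-(4,4,5,5-tetramethyl-1,3,2-dioxaborolan-2-yl)phenol
Conditions: B2pin2, Pd(dppf)Cl2 (3 mol %), KOAc, dioxane, 85 °C
Reagents that add atoms: bis(pinacolato)diboron CC1(C)OB(B2OC(C)(C)C(C)(C)O2)OC1(C)C
Why: Miyaura borylation of the aryl bromide tolerates the free phenol and the allyl group under the weak acetate base.

Step 14
Reactants: 19 (2R,4aS,7R,8aS)-2-(4-allyl-2-chlorophenoxy)-2,4a-dimethyl-7-{2-[(triethylsilyl)oxy]propan-2-yl}decahydronaphthalene; 21 2-allyl-4-(4,4,5,5-tetramethyl-1,3,2-dioxaborolan-2-yl)phenol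
Product: 22 3,5'-diallyl-2'-{[(2R,4aS,7R,8aS)-2,4a-dimethyl-7-{2-[(triethylsilyl)oxy]propan-2-yl}decahydronaphthalen-2-yl]oxy}-[1,1'-biphenyl]-4-ol
Conditions: Pd(OAc)2 (5 mol %), SPhos (10 mol %), K3PO4, toluene/H2O 10:1, 90 °C
Reagents that add atoms: none
Why: Suzuki–Miyaura coupling of the hindered, electron-rich aryl chloride should proceed with the bulky dialkylbiarylphosphine, and the basic medium leaves the acid-sensitive tertiary aryl ether intact.

Step 15
Reactants: 22 3,5'-diallyl-2'-{[(2R,4aS,7R,8aS)-2,4a-dimethyl-7-{2-[(triethylsilyl)oxy]propan-2-yl}decahydronaphthalen-2-yl]oxy}-[1,1'-biphenyl]-4-ol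
Product: 23 3,5'-diallyl-2'-{[(2R,4aS,7R,8aS)-7-(2-hydroxypropan-2-yl)-2,4a-dimethyldecahydronaphthalen-2-yl]oxy}-[1,1'-biphenyl]-4-ol
Conditions: TBAF (3 equiv), THF, rt → 50 °C
Reagents that add atoms: none
Why: Fluoride desilylation should free the tertiary alcohol under basic conditions, which the tertiary alkyl aryl ether and the allyl groups tolerate.

**Compound list**

1 | 5-methoxy-2-methylbenzaldehyde | COc1ccc(C)c(C=O)c1 | starting material
2 | 3-(triphenylphosphoranylidene)oxolan-2-one | O=C1OCCC1=P(c1ccccc1)(c1ccccc1)c1ccccc1 | starting material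
3 | (E)-3-[(5-methoxy-2-methylphenyl)methylidene]oxolan-2-one | O=C1OCC/C1=C\c1cc(OC)ccc1C | intermediate
4 | (S)-3-[(5-methoxy-2-methylphenyl)methyl]oxolan-2-one | O=C1OCC[C@@H]1Cc1cc(OC)ccc1C | intermediate
5 | dibromoboranyl (2S)-4-bromo-2-({5-[(dibromoboranyl)oxy]-2-methylphenyl}methyl)butanoate | BrCC[C@H](Cc1cc(OB(Br)Br)ccc1C)C(=O)OB(Br)Br | intermediate
6 | methyl (2S)-4-bromo-2-[(5-hydroxy-2-methylphenyl)methyl]butanoate | COC(=O)[C@H](CCBr)Cc1cc(O)ccc1C | intermediate
7 | 3-[(2S)-4-bromo-2-(2-hydroxypropan-2-yl)butyl]-4-methylphenol | CC(C)(O)[C@H](CCBr)Cc1cc(O)ccc1C | intermediate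
8 | triethyl({2-[(2S)-4-bromo-1-{2-methyl-5-[(triethylsilyl)oxy]phenyl}butan-2-yl]propan-2-yl}oxy)silane | CC[Si](CC)(CC)OC(C)(C)[C@H](CCBr)Cc1cc(O[Si](CC)(CC)CC)ccc1C | intermediate
9 | tetrabutylammonium 3-[(2S)-4-bromo-2-{2-[(triethylsilyl)oxy]propan-2-yl}butyl]-4-methylphenoxide | CC[Si](CC)(CC)OC(C)(C)[C@H](CCBr)Cc1cc([O-])ccc1C.CCCC[N+](CCCC)(CCCC)CCCC | intermediate
10 | (4aS,7R)-4a-methyl-7-{2-[(triethylsilyl)oxy]propan-2-yl}-5,6,7,8-tetrahydronaphthalen-2(4aH)-one | O=C1C=C[C@]2(C)CC[C@@H](C(C)(C)O[Si](CC)(CC)CC)CC2=C1 | intermediate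
11 | (4aS,7R)-4a-methyl-7-{2-[(triethylsilyl)oxy]propan-2-yl}-4,4a,5,6,7,8-hexahydronaphthalen-2(3H)-one | O=C1CC[C@]2(C)CC[C@@H](C(C)(C)O[Si](CC)(CC)CC)CC2=C1 | intermediate
12 | (4aS,7R,8aS)-4a-methyl-7-{2-[(triethylsilyl)oxy]propan-2-yl}octahydronaphthalen-2(1H)-one (trans-fused) | O=C1CC[C@]2(C)CC[C@@H](C(C)(C)O[Si](CC)(CC)CC)C[C@H]2C1 | intermediate
13 | (2R,4aS,7R,8aS)-2,4a-dimethyl-7-{2-[(triethylsilyl)oxy]propan-2-yl}decahydronaphthalen-2-ol (axial OH) | O[C@]1(C)CC[C@]2(C)CC[C@@H](C(C)(C)O[Si](CC)(CC)CC)C[C@H]2C1 | intermediate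
14 | 4-bromo-2-chloro-1-iodobenzene | Clc1cc(Br)ccc1I | starting material
15 | 4-bromo-2-chloro-1-[hydroxy(tosyloxy)iodo]benzene | O[I](OS(=O)(=O)c1ccc(C)cc1)c1ccc(Br)cc1Cl | intermediate
16 | (4-bromo-2-chlorophenyl)(2,4,6-trimethoxyphenyl)iodonium 4-methylbenzenesulfonate | COc1cc(OC)c([I+]c2ccc(Br)cc2Cl)c(OC)c1.Cc1ccc(S(=O)(=O)[O-])cc1 | intermediate
17 | sodium (2R,4aS,7R,8aS)-2,4a-dimethyl-7-{2-[(triethylsilyl)oxy]propan-2-yl}decahydronaphthalen-2-olate | [Na+].[O-][C@]1(C)CC[C@]2(C)CC[C@@H](C(C)(C)O[Si](CC)(CC)CC)C[C@H]2C1 | intermediate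
18 | (2R,4aS,7R,8aS)-2-(4-bromo-2-chlorophenoxy)-2,4a-dimethyl-7-{2-[(triethylsilyl)oxy]propan-2-yl}decahydronaphthalene | Clc1cc(Br)ccc1O[C@]1(C)CC[C@]2(C)CC[C@@H](C(C)(C)O[Si](CC)(CC)CC)C[C@H]2C1 | intermediate
19 | (2R,4aS,7R,8aS)-2-(4-allyl-2-chlorophenoxy)-2,4a-dimethyl-7-{2-[(triethylsilyl)oxy]propan-2-yl}decahydronaphthalene | C=CCc1ccc(O[C@]2(C)CC[C@]3(C)CC[C@@H](C(C)(C)O[Si](CC)(CC)CC)C[C@H]3C2)c(Cl)c1 | intermediate
20 | 2-allyl-4-bromophenol | C=CCc1cc(Br)ccc1O | starting material
21 | 2-allyl-4-(4,4,5,5-tetramethyl-1,3,2-dioxaborolan-2-yl)phenol | C=CCc1cc(B2OC(C)(C)C(C)(C)O2)ccc1O | intermediate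
22 | 3,5'-diallyl-2'-{[(2R,4aS,7R,8aS)-2,4a-dimethyl-7-{2-[(triethylsilyl)oxy]propan-2-yl}decahydronaphthalen-2-yl]oxy}-[1,1'-biphenyl]-4-ol | C=CCc1ccc(O[C@]2(C)CC[C@]3(C)CC[C@@H](C(C)(C)O[Si](CC)(CC)CC)C[C@H]3C2)c(-c2ccc(O)c(CC=C)c2)c1 | intermediate
23 | 3,5'-diallyl-2'-{[(2R,4aS,7R,8aS)-7-(2-hydroxypropan-2-yl)-2,4a-dimethyldecahydronaphthalen-2-yl]oxy}-[1,1'-biphenyl]-4-ol | C=CCc1ccc(O[C@]2(C)CC[C@]3(C)CC[C@@H](C(C)(C)O)C[C@H]3C2)c(-c2ccc(O)c(CC=C)c2)c1 | target

**Step count**

Total: 15 steps (13 in the main line, 2 for the coupling partners 16 and 21). Longest linear sequence: 13 steps (steps 1–9, 11, 12, 14, 15).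

**Steps most likely to fail, with fallbacks**

1. Step 6. The ring closure may leak to the unsubstituted ortho carbon of the phenoxide (which would rearomatize to a tetralinol), or intermolecular O-alkylation may compete. The fallback closes both ortho positions with bromine before cyclization. It sets out from 7: NBS (2.05 equiv, MeCN, 0 °C) should give 2,6-dibromo-3-[(2S)-4-bromo-2-(2-hydroxypropan-2-yl)butyl]-4-methylphenol F1. Silylation as in step 5 (TESOTf, 2,6-lutidine) should give the bis(triethylsilyl) ether of F1, F2. TBAF under the conditions of step 6 should then give (4aS,7R)-1,3-dibromo-4a-methyl-7-{2-[(triethylsilyl)oxy]propan-2-yl}-5,6,7,8-tetrahydronaphthalen-2(4aH)-one F3, the para carbon being the only carbon site left and the oxygen being shielded. Formate hydrogenolysis of the two vinylic C–Br bonds (Pd(OAc)2, PPh3, HCO2H, Et3N, DMF, 60 °C) comes back to the route at 10.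

2. Step 11. Ligand coupling at the hindered axial tertiary alkoxide may be slow, so that base-induced decomposition of the iodonium salt takes over. The fallback is nucleophilic aromatic substitution on a nitro-activated aryl fluoride. It sets out from 13: KH, 18-crown-6, THF, then 2-chloro-1-fluoro-4-nitrobenzene should give (2R,4aS,7R,8aS)-2-(2-chloro-4-nitrophenoxy)-2,4a-dimethyl-7-{2-[(triethylsilyl)oxy]propan-2-yl}decahydronaphthalene F4. Hydrogenation over sulfided Pt/C (H2, EtOAc) should reduce the nitro group without touching C–Cl and give 3-chloro-4-{[(2R,4aS,7R,8aS)-2,4a-dimethyl-7-{2-[(triethylsilyl)oxy]propan-2-yl}decahydronaphthalen-2-yl]oxy}aniline F5. Sandmeyer bromination under neutral conditions (t-BuONO, CuBr2, MeCN) comes back to the route at 18.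

3. Step 2. Face discrimination on the hindered, ortho-substituted trisubstituted alkene may be insufficient (low enantiomeric purity). The fallback is an oxazolidinone-auxiliary alkylation. It sets out from 1: NaBH4 (MeOH) should give (5-methoxy-2-methylphenyl)methanol F6, and PBr3 (Et2O) should give 2-(bromomethyl)-4-methoxy-1-methylbenzene F7. (S)-4-Benzyloxazolidin-2-one is acylated (n-BuLi, pent-4-enoyl chloride) to (S)-4-benzyl-3-(pent-4-enoyl)oxazolidin-2-one F8. Alkylation of its chelated Z-enolate with F7 (NaHMDS, THF, −78 °C), anti to the benzyl group, should give (S)-4-benzyl-3-[(R)-2-(5-methoxy-2-methylbenzyl)pent-4-enoyl]oxazolidin-2-one F9. Ozonolysis with reductive work-up (O3, CH2Cl2/MeOH, −78 °C; NaBH4) should give the primary alkoxide, which closes onto the imide carbonyl, releases the auxiliary and comes back to the route at 4.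

**Further compounds**

F1 | step 6 | 2,6-dibromo-3-[(2S)-4-bromo-2-(2-hydroxypropan-2-yl)butyl]-4-methylphenol | CC(C)(O)[C@H](CCBr)Cc1c(Br)c(O)c(Br)cc1C
F2 | step 6 | bis(triethylsilyl) ether of F1 (aryl and tertiary oxygen) | CC[Si](CC)(CC)OC(C)(C)[C@H](CCBr)Cc1c(Br)c(O[Si](CC)(CC)CC)c(Br)cc1C
F3 | step 6 | (4aS,7R)-1,3-dibromo-4a-methyl-7-{2-[(triethylsilyl)oxy]propan-2-yl}-5,6,7,8-tetrahydronaphthalen-2(4aH)-one | O=C1C(Br)=C[C@]2(C)CC[C@@H](C(C)(C)O[Si](CC)(CC)CC)CC2=C1Br
F4 | step 11 | (2R,4aS,7R,8aS)-2-(2-chloro-4-nitrophenoxy)-2,4a-dimethyl-7-{2-[(triethylsilyl)oxy]propan-2-yl}decahydronaphthalene | O=[N+]([O-])c1ccc(O[C@]2(C)CC[C@]3(C)CC[C@@H](C(C)(C)O[Si](CC)(CC)CC)C[C@H]3C2)c(Cl)c1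
F5 | step 11 | 3-chloro-4-{[(2R,4aS,7R,8aS)-2,4a-dimethyl-7-{2-[(triethylsilyl)oxy]propan-2-yl}decahydronaphthalen-2-yl]oxy}aniline | Nc1ccc(O[C@]2(C)CC[C@]3(C)CC[C@@H](C(C)(C)O[Si](CC)(CC)CC)C[C@H]3C2)c(Cl)c1
F6 | step 2 | (5-methoxy-2-methylphenyl)methanol | COc1ccc(C)c(CO)c1
F7 | step 2 | 2-(bromomethyl)-4-methoxy-1-methylbenzene | COc1ccc(C)c(CBr)c1
F8 | step 2 | (S)-4-benzyl-3-(pent-4-enoyl)oxazolidin-2-one | C=CCCC(=O)N1[C@@H](Cc2ccccc2)COC1=O
F9 | step 2 | (S)-4-benzyl-3-[(R)-2-(5-methoxy-2-methylbenzyl)pent-4-enoyl]oxazolidin-2-one | C=CC[C@H](Cc1cc(OC)ccc1C)C(=O)N1[C@@H](Cc2ccccc2)COC1=O
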